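**Retrosynthetic overview**
1. Target ⇐ C20 desilylation and C9 oxidation ⇐ ten-membered ring closed last by ring-closing metathesis at C5=C6 of a seco-diene that already holds ring A and the γ-lactone.
2. γ-Lactone (C7, C8) ⇐ hydroxyl-directed epoxidation and lactonisation of a dienol formed by joining fragment 1 (ring A aldehyde, C1–C5, C9–C16, C20) to fragment 2 (enyne ester, C6–C8, C17–C19) at C8–C9 by a nickel-catalysed reductive alkyne–aldehyde coupling.
3. Fragment 1 ⇐ ring A by Ireland–Claisen ring contraction of a trans δ-lactone (forms C1–C10, sets C1 and C10); the lactone ⇐ asymmetric vinylogous aldol and syn reduction; the C2–C5 arm ⇐ organolithium addition and anti reduction.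
4. Fragment 2 ⇐ (S)-Roche ester (C17) by alkyne homologation and Sonogashira vinylation.
5. Ring order: sacrificial δ-lactone → cyclohexene ring A → γ-lactone → ten-membered ring.

Assumption: atom labels C1–C20 are the briarane numbering of the target (C1 quaternary, C2 and C14 acetoxy carbons, C5=C6, C7 lactone O–CH, C8 tertiary carbinol, C9 ketone, C10 ring-fusion CH, C11=C12, C17 lactone α-carbon, C19 lactone carbonyl, C20 CH2OH). Compounds 2–4 are E/Z mixtures and 14–17 are epimer mixtures at the methyl-bearing carbon next to the ester carbonyl (C1, planarised in step 11), so these elements are left undefined in the SMILES.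

**Reagents for fragment 1**

Step 1
Reactants: 1 methyl 2-methyl-3-oxobutanoate
Product: 2 methyl 2-methyl-3-[(trimethylsilyl)oxy]but-2-enoate
Conditions: TMSCl, Et3N, hexane, rt
Reagents that add atoms: chlorotrimethylsilane, C[Si](C)(C)Cl
Why: O-silylation of the enolised β-keto ester (silyl enol ether formation) frees the γ-methyl group for deprotonation.

Step 2
Reactants: 2 methyl 2-methyl-3-[(trimethylsilyl)oxy]but-2-enoate
Product: 4 1-methoxy-2-methyl-1,3-bis[(trimethylsilyl)oxy]buta-1,3-diene, via lithium dienolate 3 (not isolated)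
Conditions: LiN(iPr)2, THF, −78 °C; TMSCl, −78 °C → rt
Reagents that add atoms: chlorotrimethylsilane, C[Si](C)(C)Cl
Why: kinetic γ-deprotonation and O-silylation give the Chan-type bis-silyl diene (silyl ketene acetal formation).

Step 3
Reactants: 5 3-methylbut-3-en-1-ol
Product: 6 4-iodo-2-methylbut-1-ene
Conditions: PPh3, imidazole, iodine, CH2Cl2, 0 °C → rt
Reagents that add atoms: iodine, [I][I]
Why: Appel-type iodination of a primary alcohol; no stereocentre is involved.

**Fragment 1 (ring A aldehyde)**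

Step 4
Reactants: 7 2,2-dimethoxyacetaldehyde; 8 ethyl 2-bromo-2-(triphenyl-λ5-phosphanylidene)acetate
Product: 9 ethyl (2Z)-2-bromo-4,4-dimethoxybut-2-enoate
Conditions: CH2Cl2, rt
Reagents that add atoms: none
Why: Wittig olefination with the stabilised α-bromo ylide puts the ester trans to the acetal carbon, which later places C9 cis to C12.

Step 5
Reactants: 9 ethyl (2Z)-2-bromo-4,4-dimethoxybut-2-enoate
Product: 10 (2Z)-2-bromo-4,4-dimethoxybut-2-en-1-ol
Conditions: iBu2AlH (2.2 equiv), CH2Cl2, −78 °C; aq. KNaC4H4O6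
Reagents that add atoms: none
Why: hydride 1,2-reduction of the enoate gives the allylic alcohol (future C20) and leaves the vinyl bromide and acetal untouched.

Step 6
Reactants: 10 (2Z)-2-bromo-4,4-dimethoxybut-2-en-1-ol
Product: 11 {[(2Z)-2-bromo-4,4-dimethoxybut-2-en-1-yl]oxy}(tert-butyl)diphenylsilane
Conditions: TBDPSCl, imidazole, DMF, rt
Reagents that add atoms: tert-butyl(chloro)diphenylsilane, CC(C)(C)[Si](Cl)(c1ccccc1)c1ccccc1
Why: silylation of the primary alcohol; the TBDPS ether is the only protecting group carried to the last step.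

Step 7
Reactants: 11 {[(2Z)-2-bromo-4,4-dimethoxybut-2-en-1-yl]oxy}(tert-butyl)diphenylsilane
Product: 13 (2Z)-2-({[tert-butyl(diphenyl)silyl]oxy}methyl)-4,4-dimethoxybut-2-enal, via alkenyllithium 12 (not isolated)
Conditions: t-BuLi (2.1 equiv), Et2O, −78 °C; DMF; H2O
Reagents that add atoms: N,N-dimethylformamide, CN(C)C=O
Why: bromine–lithium exchange with retention of alkene geometry, then formylation with DMF, gives the enal with CHO (C12) cis to the acetal carbon (C9).

Step 8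
Reactants: 13 (2Z)-2-({[tert-butyl(diphenyl)silyl]oxy}methyl)-4,4-dimethoxybut-2-enal; 4 1-methoxy-2-methyl-1,3-bis[(trimethylsilyl)oxy]buta-1,3-diene
Product: 15 methyl (5R,6Z)-6-({[tert-butyl(diphenyl)silyl]oxy}methyl)-5-hydroxy-8,8-dimethoxy-2-methyl-3-oxooct-6-enoate, via bis-silyl aldol adduct 14 (not isolated)
Conditions: Ti(OiPr)4 (10 mol %), (R)-BINOL (10 mol %), 4 Å MS, THF, −78 → −20 °C; then PPTS, MeOH, 0 °C
Reagents that add atoms: none
Why: catalytic asymmetric vinylogous Mukaiyama aldol; the BINOL–titanium complex selects the aldehyde face and sets C12 (R), from which all ring A centres are relayed (the ligand antipode is used if the induction sense proves opposite).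

Step 9
Reactants: 15 methyl (5R,6Z)-6-({[tert-butyl(diphenyl)silyl]oxy}methyl)-5-hydroxy-8,8-dimethoxy-2-methyl-3-oxooct-6-enoate
Product: 16 methyl (3S,5R,6Z)-6-({[tert-butyl(diphenyl)silyl]oxy}methyl)-3,5-dihydroxy-8,8-dimethoxy-2-methyloct-6-enoate
Conditions: Et2BOMe, NaBH4, THF–MeOH (4:1), −78 °C
Reagents that add atoms: none
Why: Narasaka–Prasad reduction; external hydride attacks the boron chelate to give the 1,3-syn diol, setting C14 (S) from C12.

Step 10
Reactants: 16 methyl (3S,5R,6Z)-6-({[tert-butyl(diphenyl)silyl]oxy}methyl)-3,5-dihydroxy-8,8-dimethoxy-2-methyloct-6-enoate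
Product: 17 (4S,6R)-6-[(2Z)-1-{[tert-butyl(diphenyl)silyl]oxy}-4,4-dimethoxybut-2-en-2-yl]-4-hydroxy-3-methyloxan-2-one
Conditions: PPTS (cat.), benzene, 60 °C
Reagents that add atoms: none
Why: acid-catalysed lactonisation of the δ-hydroxy ester; the syn diol gives the trans-4,6 δ-lactone that the ring contraction needs.

Step 11
Reactants: 17 (4S,6R)-6-[(2Z)-1-{[tert-butyl(diphenyl)silyl]oxy}-4,4-dimethoxybut-2-en-2-yl]-4-hydroxy-3-methyloxan-2-one
Product: 20 (1R,2S,6S)-3-({[tert-butyl(diphenyl)silyl]oxy}methyl)-2-(dimethoxymethyl)-6-hydroxy-1-methylcyclohex-3-ene-1-carboxylic acid, via silyl ketene acetal 18 (not isolated), via bis-silylated acid 19 (not isolated)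
Conditions: LiN(iPr)2 (2.4 equiv), TMSCl, Et3N, THF, −78 → 60 °C; then K2CO3, MeOH; pH 5 work-up
Reagents that add atoms: none
Why: Ireland–Claisen ring contraction of the lactone ketene acetal through the enforced boat transition state forms C1–C10 on the face bearing the alkenyl group, so C2 ends cis to the C14 oxygen and, from the Z alkene, C9 ends trans to C2; the alkoxide dianion prevents β-elimination.

Step 12
Reactants: 20 (1R,2S,6S)-3-({[tert-butyl(diphenyl)silyl]oxy}methyl)-2-(dimethoxymethyl)-6-hydroxy-1-methylcyclohex-3-ene-1-carboxylic acid; 6 4-iodo-2-methylbut-1-ene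
Product: 22 1-[(1R,2S,6S)-3-({[tert-butyl(diphenyl)silyl]oxy}methyl)-2-(dimethoxymethyl)-6-hydroxy-1-methylcyclohex-3-en-1-yl]-4-methylpent-4-en-1-one, via organolithium 21 (not isolated)
Conditions: 6, t-BuLi (2 equiv), pentane–Et2O, −78 °C; then 20 (0.25 equiv), THF, −78 → 0 °C; H2O
Reagents that add atoms: none
Why: organolithium addition to the lithium carboxylate stops at the gem-diolate and gives the ketone on work-up (acid-to-ketone conversion), installing C3–C5 with the isopropenyl metathesis handle.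

Step 13
Reactants: 22 1-[(1R,2S,6S)-3-({[tert-butyl(diphenyl)silyl]oxy}methyl)-2-(dimethoxymethyl)-6-hydroxy-1-methylcyclohex-3-en-1-yl]-4-methylpent-4-en-1-one
Product: 23 (1S,5S,6S)-4-({[tert-butyl(diphenyl)silyl]oxy}methyl)-5-(dimethoxymethyl)-6-[(1S)-1-hydroxy-4-methylpent-4-en-1-yl]-6-methylcyclohex-3-en-1-ol
Conditions: Me4NBH(OAc)3, MeCN–AcOH (1:1), −30 °C
Reagents that add atoms: none
Why: Evans–Saksena reduction; hydride is delivered intramolecularly from the C14 alkoxyborohydride to give the 1,3-anti diol, which is C2 (S).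

Step 14
Reactants: 23 (1S,5S,6S)-4-({[tert-butyl(diphenyl)silyl]oxy}methyl)-5-(dimethoxymethyl)-6-[(1S)-1-hydroxy-4-methylpent-4-en-1-yl]-6-methylcyclohex-3-en-1-ol
Product: 24 (1S,5S,6S)-6-[(1S)-1-(acetyloxy)-4-methylpent-4-en-1-yl]-4-({[tert-butyl(diphenyl)silyl]oxy}methyl)-5-(dimethoxymethyl)-6-methylcyclohex-3-en-1-yl acetate
Conditions: Ac2O, pyridine, DMAP (cat.), CH2Cl2, rt
Reagents that add atoms: acetic anhydride, CC(=O)OC(C)=O
Why: acylation of both secondary alcohols installs the two acetates of the target, which tolerate every later step.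

Step 15
Reactants: 24 (1S,5S,6S)-6-[(1S)-1-(acetyloxy)-4-methylpent-4-en-1-yl]-4-({[tert-butyl(diphenyl)silyl]oxy}methyl)-5-(dimethoxymethyl)-6-methylcyclohex-3-en-1-yl acetate
Product: 25 (1S,5S,6S)-6-[(1S)-1-(acetyloxy)-4-methylpent-4-en-1-yl]-4-({[tert-butyl(diphenyl)silyl]oxy}methyl)-5-formyl-6-methylcyclohex-3-en-1-yl acetate
Conditions: TESOTf, 2,4,6-collidine, CH2Cl2, 0 °C; then H2O
Reagents that add atoms: water, O
Why: near-neutral acetal cleavage through a collidinium intermediate unveils the C9 aldehyde without acid that could epimerise C10 or conjugate the β,γ-alkene.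

**Fragment 2 (enyne ester)**

Step 16
Reactants: 26 methyl (2S)-3-hydroxy-2-methylpropanoate
Product: 27 methyl (2S)-3-{[tert-butyl(dimethyl)silyl]oxy}-2-methylpropanoate
Conditions: TBSCl, imidazole, CH2Cl2, rt
Reagents that add atoms: tert-butyl(chloro)dimethylsilane, CC(C)(C)[Si](C)(C)Cl
Why: silyl protection of the Roche ester hydroxyl (future C19); the chiral-pool centre becomes C17.

Step 17
Reactants: 27 methyl (2S)-3-{[tert-butyl(dimethyl)silyl]oxy}-2-methylpropanoate
Product: 28 (2S)-3-{[tert-butyl(dimethyl)silyl]oxy}-2-methylpropanal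
Conditions: iBu2AlH (1.1 equiv), CH2Cl2, −78 °C; aq. KNaC4H4O6
Reagents that add atoms: none
Why: partial hydride reduction of the ester at low temperature stops at the aldehyde (future C8).

Step 18
Reactants: 28 (2S)-3-{[tert-butyl(dimethyl)silyl]oxy}-2-methylpropanal
Product: 29 tert-butyl(dimethyl){[(2R)-2-methylbut-3-yn-1-yl]oxy}silane
Conditions: dimethyl (1-diazo-2-oxopropyl)phosphonate, K2CO3, MeOH, 0 °C → rt
Reagents that add atoms: dimethyl (1-diazo-2-oxopropyl)phosphonate, CC(=O)C(=[N+]=[N-])P(=O)(OC)OC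
Why: Ohira–Bestmann (Seyferth–Gilbert) homologation adds C7 as a terminal alkyne under base mild enough to keep the α-centre.

Step 19
Reactants: 29 tert-butyl(dimethyl){[(2R)-2-methylbut-3-yn-1-yl]oxy}silane
Product: 30 tert-butyl(dimethyl){[(2R)-2-methylhex-5-en-3-yn-1-yl]oxy}silane
Conditions: bromoethene, PdCl2(PPh3)2 (3 mol %), CuI (6 mol %), iPr2NH, THF, 0 °C → rt
Reagents that add atoms: bromoethene, C=CBr
Why: Sonogashira coupling attaches the vinyl group (C6 and the carbon later lost as ethene).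

Step 20
Reactants: 30 tert-butyl(dimethyl){[(2R)-2-methylhex-5-en-3-yn-1-yl]oxy}silane
Product: 31 (2R)-2-methylhex-5-en-3-ynoic acid
Conditions: CrO3, H2SO4, acetone–H2O, 0 °C
Reagents that add atoms: water, O
Why: Jones conditions cleave the silyl ether and oxidise the primary alcohol to the acid in one operation, and the acidic medium avoids base-induced alkyne–allene isomerisation at C17.

Step 21
Reactants: 31 (2R)-2-methylhex-5-en-3-ynoic acid
Product: 32 tert-butyl (2R)-2-methylhex-5-en-3-ynoate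
Conditions: tert-butyl 2,2,2-trichloroacetimidate, cyclohexane–CH2Cl2, rt
Reagents that add atoms: tert-butyl 2,2,2-trichloroacetimidate, CC(C)(C)OC(=N)C(Cl)(Cl)Cl
Why: base-free tert-butylation gives an ester that can later lactonise with loss of isobutene.

**Union and endgame**

Step 22
Reactants: 25 (1S,5S,6S)-6-[(1S)-1-(acetyloxy)-4-methylpent-4-en-1-yl]-4-({[tert-butyl(diphenyl)silyl]oxy}methyl)-5-formyl-6-methylcyclohex-3-en-1-yl acetate; 32 tert-butyl (2R)-2-methylhex-5-en-3-ynoate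
Product: 33 (9R)-dienol tert-butyl ester (C8–C9 joined; C7=C8 E; 17R)
Conditions: Ni(cod)2 (10 mol %), PCyp3 (20 mol %), Et3B (2 equiv), EtOAc, rt; aq. NaHCO3
Reagents that add atoms: none
Why: nickel-catalysed reductive coupling of a 1,3-enyne with an aldehyde is alkene-directed to the alkyne carbon remote from the vinyl group, adds H and carbon cis to give the E diene, and follows Felkin–Anh attack anti to quaternary C1 to give the 9R carbinol.

Step 23
Reactants: 33 (9R)-dienol tert-butyl ester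
Product: 35 seco-lactone (γ-lactone closed; C8 tertiary OH; C9 carbinol; vinyl on C7), via epoxy alcohol 34 (not isolated)
Conditions: VO(acac)2 (5 mol %), t-BuOOH, CH2Cl2, 0 °C; then CSA (10 mol %), 0 °C → rt
Reagents that add atoms: tert-butyl hydroperoxide, CC(C)(C)OO
Why: hydroxyl-directed epoxidation delivers oxygen syn to the C9 hydroxyl in the A(1,2)-minimised (erythro) transition state to set C8, and the ester carbonyl then opens the vinyl epoxide at allylic C7 with inversion to set C7 and close the γ-lactone.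

Step 24
Reactants: 35 seco-lactone
Product: 36 (9R)-hydroxy macrocycle (target skeleton with C9 carbinol and C20 silyl ether)
Conditions: second-generation Hoveyda–Grubbs catalyst (15 mol %), toluene (1 mM), 80 °C
Reagents that add atoms: none
Why: ring-closing metathesis between the C7 vinyl and the C5 isopropenyl group closes the ten-membered ring, where ring strain should favour the Z trisubstituted alkene; the ring A alkene is too hindered to react.

Step 25
Reactants: 36 (9R)-hydroxy macrocycle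
Product: 37 C9 ketone (20-O-silyl ether of the target)
Conditions: Dess–Martin periodinane, NaHCO3, CH2Cl2, 0 °C → rt
Reagents that add atoms: none
Why: buffered periodinane oxidation of the only secondary alcohol gives the C9 ketone without base that could epimerise C10; the tertiary C8 hydroxyl cannot react.

Step 26
Reactants: 37 C9 ketone
Product: 38 CNP0140109.1
Conditions: HF·pyridine, pyridine, THF, 0 °C → rt
Reagents that add atoms: none
Why: fluoride-mediated desilylation frees the C20 alcohol and leaves acetates, lactone and the β,γ-unsaturated ketone intact.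

**Compound list**
1 | methyl 2-methyl-3-oxobutanoate | COC(=O)C(C)C(C)=O | starting material
2 | methyl 2-methyl-3-[(trimethylsilyl)oxy]but-2-enoate (E/Z mixture) | COC(=O)C(C)=C(C)O[Si](C)(C)C | intermediate
3 | lithium dienolate of 2 (lithium 1-methoxy-2-methyl-3-[(trimethylsilyl)oxy]buta-1,3-dien-1-olate) | COC(O[Li])=C(C)C(=C)O[Si](C)(C)C | intermediate
4 | 1-methoxy-2-methyl-1,3-bis[(trimethylsilyl)oxy]buta-1,3-diene | COC(O[Si](C)(C)C)=C(C)C(=C)O[Si](C)(C)C | intermediate
5 | 3-methylbut-3-en-1-ol | C=C(C)CCO | starting material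
6 | 4-iodo-2-methylbut-1-ene | C=C(C)CCI | intermediate
7 | 2,2-dimethoxyacetaldehyde | COC(OC)C=O | starting material
8 | ethyl 2-bromo-2-(triphenyl-λ5-phosphanylidene)acetate | CCOC(=O)C(Br)=P(c1ccccc1)(c1ccccc1)c1ccccc1 | starting material
9 | ethyl (2Z)-2-bromo-4,4-dimethoxybut-2-enoate | CCOC(=O)/C(Br)=C/C(OC)OC | intermediate
10 | (2Z)-2-bromo-4,4-dimethoxybut-2-en-1-ol | OC/C(Br)=C/C(OC)OC | intermediate
11 | {[(2Z)-2-bromo-4,4-dimethoxybut-2-en-1-yl]oxy}(tert-butyl)diphenylsilane | COC(OC)/C=C(Br)/CO[Si](c1ccccc1)(c1ccccc1)C(C)(C)C | intermediate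
12 | alkenyllithium from 11 (lithium in place of bromine, geometry retained) | COC(OC)/C=C([Li])/CO[Si](c1ccccc1)(c1ccccc1)C(C)(C)C | intermediate
13 | (2Z)-2-({[tert-butyl(diphenyl)silyl]oxy}methyl)-4,4-dimethoxybut-2-enal | COC(OC)/C=C(C=O)/CO[Si](c1ccccc1)(c1ccccc1)C(C)(C)C | intermediate
14 | methyl (5R,6Z)-6-({[tert-butyl(diphenyl)silyl]oxy}methyl)-8,8-dimethoxy-2-methyl-3,5-bis[(trimethylsilyl)oxy]octa-2,6-dienoate | COC(=O)C(C)=C(O[Si](C)(C)C)C[C@@H](O[Si](C)(C)C)/C(CO[Si](c1ccccc1)(c1ccccc1)C(C)(C)C)=C\C(OC)OC | intermediate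
15 | methyl (5R,6Z)-6-({[tert-butyl(diphenyl)silyl]oxy}methyl)-5-hydroxy-8,8-dimethoxy-2-methyl-3-oxooct-6-enoate (2-epimers) | COC(=O)C(C)C(=O)C[C@@H](O)/C(CO[Si](c1ccccc1)(c1ccccc1)C(C)(C)C)=C\C(OC)OC | intermediate
16 | methyl (3S,5R,6Z)-6-({[tert-butyl(diphenyl)silyl]oxy}methyl)-3,5-dihydroxy-8,8-dimethoxy-2-methyloct-6-enoate (2-epimers) | COC(=O)C(C)[C@@H](O)C[C@@H](O)/C(CO[Si](c1ccccc1)(c1ccccc1)C(C)(C)C)=C\C(OC)OC | intermediate
17 | (4S,6R)-6-[(2Z)-1-{[tert-butyl(diphenyl)silyl]oxy}-4,4-dimethoxybut-2-en-2-yl]-4-hydroxy-3-methyloxan-2-one (3-epimers) | O=C1C(C)[C@@H](O)C[C@@H](O1)/C(CO[Si](c2ccccc2)(c2ccccc2)C(C)(C)C)=C\C(OC)OC | intermediate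
18 | O-trimethylsilyl ketene acetal of 17 with the C4 oxygen also silylated: {[(2R,4S)-2-[(2Z)-1-{[tert-butyl(diphenyl)silyl]oxy}-4,4-dimethoxybut-2-en-2-yl]-5-methyl-4-[(trimethylsilyl)oxy]-3,4-dihydro-2H-pyran-6-yl]oxy}trimethylsilane | C[Si](C)(C)OC1=C(C)[C@@H](O[Si](C)(C)C)C[C@@H](O1)/C(CO[Si](c2ccccc2)(c2ccccc2)C(C)(C)C)=C\C(OC)OC | intermediate
19 | trimethylsilyl (1R,2S,6S)-3-({[tert-butyl(diphenyl)silyl]oxy}methyl)-2-(dimethoxymethyl)-1-methyl-6-[(trimethylsilyl)oxy]cyclohex-3-ene-1-carboxylate | C[Si](C)(C)O[C@H]1CC=C(CO[Si](c2ccccc2)(c2ccccc2)C(C)(C)C)[C@H](C(OC)OC)[C@@]1(C)C(=O)O[Si](C)(C)C | intermediate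
20 | (1R,2S,6S)-3-({[tert-butyl(diphenyl)silyl]oxy}methyl)-2-(dimethoxymethyl)-6-hydroxy-1-methylcyclohex-3-ene-1-carboxylic acid | O[C@H]1CC=C(CO[Si](c2ccccc2)(c2ccccc2)C(C)(C)C)[C@H](C(OC)OC)[C@@]1(C)C(=O)O | intermediate
21 | (3-methylbut-3-en-1-yl)lithium | [Li]CCC(C)=C | intermediate
22 | 1-[(1R,2S,6S)-3-({[tert-butyl(diphenyl)silyl]oxy}methyl)-2-(dimethoxymethyl)-6-hydroxy-1-methylcyclohex-3-en-1-yl]-4-methylpent-4-en-1-one | O[C@H]1CC=C(CO[Si](c2ccccc2)(c2ccccc2)C(C)(C)C)[C@H](C(OC)OC)[C@@]1(C)C(=O)CCC(C)=C | intermediate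
23 | (1S,5S,6S)-4-({[tert-butyl(diphenyl)silyl]oxy}methyl)-5-(dimethoxymethyl)-6-[(1S)-1-hydroxy-4-methylpent-4-en-1-yl]-6-methylcyclohex-3-en-1-ol | O[C@H]1CC=C(CO[Si](c2ccccc2)(c2ccccc2)C(C)(C)C)[C@H](C(OC)OC)[C@@]1(C)[C@@H](O)CCC(C)=C | intermediate
24 | (1S,5S,6S)-6-[(1S)-1-(acetyloxy)-4-methylpent-4-en-1-yl]-4-({[tert-butyl(diphenyl)silyl]oxy}methyl)-5-(dimethoxymethyl)-6-methylcyclohex-3-en-1-yl acetate | CC(=O)O[C@H]1CC=C(CO[Si](c2ccccc2)(c2ccccc2)C(C)(C)C)[C@H](C(OC)OC)[C@@]1(C)[C@@H](OC(C)=O)CCC(C)=C | intermediate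
25 | (1S,5S,6S)-6-[(1S)-1-(acetyloxy)-4-methylpent-4-en-1-yl]-4-({[tert-butyl(diphenyl)silyl]oxy}methyl)-5-formyl-6-methylcyclohex-3-en-1-yl acetate | CC(=O)O[C@H]1CC=C(CO[Si](c2ccccc2)(c2ccccc2)C(C)(C)C)[C@H](C=O)[C@@]1(C)[C@@H](OC(C)=O)CCC(C)=C | intermediate
26 | methyl (2S)-3-hydroxy-2-methylpropanoate | COC(=O)[C@@H](C)CO | starting material
27 | methyl (2S)-3-{[tert-butyl(dimethyl)silyl]oxy}-2-methylpropanoate | COC(=O)[C@@H](C)CO[Si](C)(C)C(C)(C)C | intermediate
28 | (2S)-3-{[tert-butyl(dimethyl)silyl]oxy}-2-methylpropanal | O=C[C@@H](C)CO[Si](C)(C)C(C)(C)C | intermediate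
29 | tert-butyl(dimethyl){[(2R)-2-methylbut-3-yn-1-yl]oxy}silane | C#C[C@@H](C)CO[Si](C)(C)C(C)(C)C | intermediate
30 | tert-butyl(dimethyl){[(2R)-2-methylhex-5-en-3-yn-1-yl]oxy}silane | C=CC#C[C@@H](C)CO[Si](C)(C)C(C)(C)C | intermediate
31 | (2R)-2-methylhex-5-en-3-ynoic acid | C=CC#C[C@@H](C)C(=O)O | intermediate
32 | tert-butyl (2R)-2-methylhex-5-en-3-ynoate | C=CC#C[C@@H](C)C(=O)OC(C)(C)C | intermediate
33 | dienol: tert-butyl (2R,3E)-2-methylhexa-3,5-dienoate bearing at C3 the (R)-hydroxymethine (C9) that carries the ring of 25 in place of its formyl group | CC(=O)O[C@H]1CC=C(CO[Si](c2ccccc2)(c2ccccc2)C(C)(C)C)[C@H]([C@@H](O)/C(=C/C=C)[C@@H](C)C(=O)OC(C)(C)C)[C@@]1(C)[C@@H](OC(C)=O)CCC(C)=C | intermediate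
34 | epoxy alcohol of 33 (C7–C8 epoxide on the face syn to the C9 hydroxyl) | CC(=O)O[C@H]1CC=C(CO[Si](c2ccccc2)(c2ccccc2)C(C)(C)C)[C@H]([C@@H](O)[C@]3(O[C@@H]3C=C)[C@@H](C)C(=O)OC(C)(C)C)[C@@]1(C)[C@@H](OC(C)=O)CCC(C)=C | intermediate
35 | seco-lactone: γ-lactone with 7-vinyl, 8-hydroxy and 17-methyl configured as in the target, (9R)-carbinol, ring A of 25 with its C5 isopropenyl arm | CC(=O)O[C@H]1CC=C(CO[Si](c2ccccc2)(c2ccccc2)C(C)(C)C)[C@H]([C@@H](O)[C@@]3(O)[C@H](C=C)OC(=O)[C@@H]3C)[C@@]1(C)[C@@H](OC(C)=O)CCC(C)=C | intermediate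
36 | (9R)-hydroxy macrocycle: target skeleton with CH(OH) at C9 and C20 as TBDPS ether, all other centres and the 5Z alkene as in the target | CC(=O)O[C@H]1CC=C(CO[Si](c4ccccc4)(c4ccccc4)C(C)(C)C)[C@@H]2[C@@H](O)[C@@]3(O)[C@H](/C=C(/C)CC[C@H](OC(C)=O)[C@]21C)OC(=O)[C@@H]3C | intermediate
37 | C9 ketone: 20-O-(tert-butyldiphenylsilyl) ether of the target | CC(=O)O[C@H]1CC=C(CO[Si](c4ccccc4)(c4ccccc4)C(C)(C)C)[C@@H]2C(=O)[C@@]3(O)[C@H](/C=C(/C)CC[C@H](OC(C)=O)[C@]21C)OC(=O)[C@@H]3C | intermediate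
38 | CNP0140109.1 | CC(=O)O[C@H]1CC=C(CO)[C@@H]2C(=O)[C@@]3(O)[C@H](/C=C(/C)CC[C@H](OC(C)=O)[C@]21C)OC(=O)[C@@H]3C | target

**Totals**
Total step count: 26.
Longest linear sequence: 17 steps (steps 4–15, then 22–26). Fragment 2 (steps 16–21) and the two reagent branches (steps 1–2 and step 3) lie off it.

**Steps most likely to fail, with fallbacks**

Step 24 (ring-closing metathesis to a ten-membered ring with a trisubstituted Z alkene). The fallback changes the order of ring formation so that the ring is closed before the trans-fused lactone stiffens the chain. It sets out from 33: metathesis between the isopropenyl group and the terminal vinyl of the diene (second-generation Grubbs catalyst, CH2Cl2, 40 °C, 1 mM) gives the ten-membered dienol F1. VO(acac)2/t-BuOOH epoxidation directed by the C9 hydroxyl then gives the macrocyclic epoxy alcohol F2, and CSA closes the γ-lactone with loss of isobutene. The route is rejoined at 36.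

Step 22 (nickel-catalysed reductive coupling with a hindered α-branched aldehyde). The fallback replaces it by a Nozaki–Hiyama–Kishi coupling of a preformed dienyl iodide. It sets out from 29: iodine in CH2Cl2 adds anti to give the (E)-diiodide F3. A Stille coupling of the less hindered terminal carbon–iodine bond with tributyl(vinyl)stannane (Pd(PPh3)4, CuI, DMF) gives the dienyl iodide F4, with iodine trans to the vinyl group. CrO3/H2SO4 gives the acid F5, and tert-butyl 2,2,2-trichloroacetimidate gives the tert-butyl ester F6. Coupling of F6 with 25 (CrCl2, NiCl2 cat., DMSO, rt) proceeds with retention of alkene geometry and the same Felkin preference. The route is rejoined at 33.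

Step 8 (asymmetric vinylogous aldol on a geometrically labile, α-branched Z enal). The fallback builds the δ-lactone by allylation, metathesis and conjugate borylation instead. It sets out from 13: Keck allylation (allyltributylstannane, Ti(OiPr)4/(R)-BINOL, CH2Cl2, −20 °C) gives the homoallylic alcohol F7. Methacryloyl chloride, Et3N and DMAP give the methacrylate F8, and the second-generation Grubbs catalyst closes the dihydropyranone F9. Copper-catalysed conjugate borylation (bis(pinacolato)diboron, CuCl, NaOtBu, DPEphos, MeOH, THF) anti to the C6 substituent gives the boronate F10, and NaBO3 oxidation with retention gives the trans hydroxy lactone. The route is rejoined at 17.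

**Further compounds**
F1 | step 24 | ten-membered dienol: ring closed at C5=C6 (Z) with the C7=C8 alkene (E), (9R)-carbinol and the tert-butyl (R)-propanoate arm on C8 still present | CC(=O)O[C@H]1CC=C(CO[Si](c4ccccc4)(c4ccccc4)C(C)(C)C)[C@@H]2[C@@H](O)/C(=C/C=C(/C)CC[C@H](OC(C)=O)[C@]21C)[C@@H](C)C(=O)OC(C)(C)C
F2 | step 24 | macrocyclic epoxy alcohol: C7–C8 epoxide of F1 syn to the C9 hydroxyl | CC(=O)O[C@H]1CC=C(CO[Si](c4ccccc4)(c4ccccc4)C(C)(C)C)[C@@H]2[C@@H](O)[C@]3(O[C@@H]3/C=C(/C)CC[C@H](OC(C)=O)[C@]21C)[C@@H](C)C(=O)OC(C)(C)C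
F3 | step 22 | tert-butyl{[(2S,3E)-3,4-diiodo-2-methylbut-3-en-1-yl]oxy}dimethylsilane | I/C=C(/I)[C@@H](C)CO[Si](C)(C)C(C)(C)C
F4 | step 22 | tert-butyl{[(2S,3E)-3-iodo-2-methylhexa-3,5-dien-1-yl]oxy}dimethylsilane | C=C/C=C(/I)[C@@H](C)CO[Si](C)(C)C(C)(C)C
F5 | step 22 | (2S,3E)-3-iodo-2-methylhexa-3,5-dienoic acid | C=C/C=C(/I)[C@@H](C)C(=O)O
F6 | step 22 | tert-butyl (2S,3E)-3-iodo-2-methylhexa-3,5-dienoate | C=C/C=C(/I)[C@@H](C)C(=O)OC(C)(C)C
F7 | step 8 | (4R,5Z)-5-({[tert-butyl(diphenyl)silyl]oxy}methyl)-7,7-dimethoxyhepta-1,5-dien-4-ol | C=CC[C@@H](O)/C(CO[Si](c1ccccc1)(c1ccccc1)C(C)(C)C)=C\C(OC)OC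
F8 | step 8 | (4R,5Z)-5-({[tert-butyl(diphenyl)silyl]oxy}methyl)-7,7-dimethoxyhepta-1,5-dien-4-yl 2-methylprop-2-enoate | C=CC[C@@H](OC(=O)C(C)=C)/C(CO[Si](c1ccccc1)(c1ccccc1)C(C)(C)C)=C\C(OC)OC
F9 | step 8 | (6R)-6-[(2Z)-1-{[tert-butyl(diphenyl)silyl]oxy}-4,4-dimethoxybut-2-en-2-yl]-3-methyl-5,6-dihydro-2H-pyran-2-one | CC1=CC[C@@H](OC1=O)/C(CO[Si](c2ccccc2)(c2ccccc2)C(C)(C)C)=C\C(OC)OC
F10 | step 8 | (4S,6R)-6-[(2Z)-1-{[tert-butyl(diphenyl)silyl]oxy}-4,4-dimethoxybut-2-en-2-yl]-3-methyl-4-(4,4,5,5-tetramethyl-1,3,2-dioxaborolan-2-yl)oxan-2-one | O=C1C(C)[C@@H](B2OC(C)(C)C(C)(C)O2)C[C@@H](O1)/C(CO[Si](c3ccccc3)(c3ccccc3)C(C)(C)C)=C\C(OC)OC
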